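## Analysis of the target

The target is a 1,2,6-trisubstituted cyclohex-4-ene. Locants used throughout: C1 carries the acyl chain, C2 the 4-hydroxy-3-methoxyphenyl ring, C3 is CH2, C4=C5 is the ring alkene, C6 carries the 3,4-dimethoxyphenyl ring. The acyl chain on C1 is the hydrogen-bonded enol of a 5-(4-hydroxy-3-methoxyphenyl)-3-oxopent-4-enoyl group, i.e. half a curcuminoid.

The three contiguous stereocentres are (1R,2S,6R). The acyl group is trans to both aryl groups and the aryl groups are cis to each other, so all three substituents can sit (pseudo)equatorially on the half-chair. C1 is α to a carbonyl and epimerisable, and with cis aryl groups its configuration is the thermodynamic one. C2 and C6 are fixed and must be set relative to each other and in the absolute sense.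

Formally the ring is the Diels–Alder adduct of a 1-arylbutadiene and a feruloyl enone, but the anti-Alder one (acyl exo), and no ring heteroatom helps to direct reagents. The feature the plan exploits is the γ,δ-unsaturated carbonyl array O=C–C1–C6–C5=C4, in which C1, C6, C5 and C4 are ring atoms: a Claisen retron inside the six-membered ring.

Sensitive groups are the enolised 1,3-diketone conjugated to an electron-rich styrene (base-labile, a Michael acceptor, no hydrogenation possible), the ring alkene with its allylic and benzylic C6–H, and two free phenols. The two ring aryl groups differ by one O-methyl only, so they must arrive separately. The difficulty is to set three contiguous carbocyclic stereocentres absolutely in the anti-Alder sense while bringing in the fragile diketone arm last.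

## Retrosynthetic reasoning

**22 ⇒ 18 + 19.** The styryl C=C of the diketone arm is cut first. This leaves the methyl diketone 18 and vanillin 19, so the base-sensitive curcuminoid arm is made in the last step from an unprotected commercial aldehyde. The forward reaction must condense at the terminal CH3 only (boron chelation secures this) and release the one protected phenol in the same acidic work-up.

**18 ⇒ 16 + 17.** The bond between the diketone CH2 and the outer carbonyl is cut, giving methyl ketone 16 and ethyl acetate 17. A crossed Claisen condensation under equilibrating conditions extends only the methyl side, because only that product is drained as a stabilised enolate.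

**16 ⇒ 15 ⇒ 13 + 14.** C1 is inverted on paper: 16 (acetyl trans to both aryl groups) comes from its all-cis epimer 15 by enolate equilibration. This is the point where the route funnels C1 to the needed configuration. The acetyl C–CH3 bond is then cut to the acid 13 and methyllithium 14.

**13 ⇒ 10 (key disconnection).** The ring bond C1–C6 is cut and C4 is joined to the carboxyl oxygen, with the alkene moved back from C4=C5 to C5=C6. C1–C6 is the only ring bond that lies between the carbonyl α-carbon and the allylic carbon of the γ,δ-unsaturated acid. The precursor is the δ-lactone 10, in which two 1,3-related centres (C2 and the carbinol carbon C4) replace three contiguous carbon stereocentres. The forward Ireland–Claisen ring contraction (through 11 and 12) must transfer the C–O chirality to C6 and close the carbocycle. Because the tether enforces a boat, it gives the all-cis acid, which is exactly the isomer that step 8 corrects at C1.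

**10 ⇒ 6 + 9.** The C2–aryl bond is cut. Conjugate arylation of the unsaturated lactone 6 with boronate 9 must occur anti to the C6 styryl group of the lactone. The resulting 4,6-trans lactone is both the kinetic product of such additions and the diastereomer that places the two aryl groups cis on the carbocycle. It can also hold the styryl arm axial, as the rearrangement requires, without a syn-axial aryl group.

**6 ⇒ 5 ⇒ 3 + 4; 3 ⇒ 1 + 2; 9 ⇒ 7 + 8.** The lactone C=C is cut (ring-closing metathesis of acrylate 5), then the ester C–O (alcohol 3 and acryloyl chloride 4), then the carbinol C–C bond (aldehyde 1 and allylstannane 2). The allylation is the only step that introduces absolute configuration; every other centre is relayed from it. Boronate 9 is the methoxymethyl ether of the commercial phenol 7, made with 8.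

## Alternatives that were turned down

**Alternative 1:** the textbook cut of C1–C6 and C2–C3 together. The forward step is a Diels–Alder reaction of (E)-1-(3,4-dimethoxyphenyl)buta-1,3-diene A1 (one Wittig step from 1) with one enone unit of curcumin A2, thermally or with a chiral Lewis acid. It is the shortest route on paper, but it was turned down for three reasons:
- The Alder endo rule places the carbonyl under the diene and leads to adduct A3, with the acyl group cis to the C6 aryl and the two aryl groups trans. That C2/C6 relation cannot be repaired by epimerising C1; the target is the exo-acyl adduct.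
- A β-aryl enone with a para-oxygen donor is a weak dienophile and A1 is an unactivated diene that dimerises under forcing conditions.
- No general catalytic method gives both exo and enantioselectivity for this acyclic diene/enone pair, and A2 offers two equivalent enone ends and a chelating diketone. The likely outcome is a racemic diastereomer mixture that needs separation and resolution.

**Alternative 2:** cut the ring alkene C4=C5. The forward step is ring-closing metathesis of the acyclic diene acid A4, itself made by a chair-type Ireland–Claisen rearrangement of the cinnamyl ester A5. The chair would give the C1/C6 trans relation directly. It was turned down because the C1/C2 relation would then rest on acyclic 1,2-induction from the β-aryl centre on the ketene acetal face, which is the weakest control at the hardest relation. A5 also needs its own asymmetric synthesis of a 3-arylhex-5-enoic acid, and ring closure costs a separate step.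

**Alternative 3:** cut both C(sp3)–aryl bonds. The forward step is a twofold Pd(OAc)2-catalysed, 8-aminoquinoline-directed β-C–H arylation of amide A6 (from commercial (S)-cyclohex-3-ene-1-carboxylic acid) with two different aryl iodides to the all-cis amide A7, followed by C1 epimerisation. The stereochemical logic is attractive and matches the chosen route. It was turned down because the ring alkene invites Heck insertion of the aryl–palladium species, and the first arylation has no reliable preference between the allylic and the homoallylic β-CH2, so two nearly identical aryl groups cannot be assigned to C6 and C2 with confidence. The hindered amide must also be converted to a ketone afterwards.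

Key step: step 6

Assumption: the enol written in the target SMILES is the hydrogen-bonded tautomer of the 1,3-diketone; the route makes the diketone, which adopts this form on its own.

## Route

Step 1
Reactants: 1 (E)-3-(3,4-dimethoxyphenyl)prop-2-enal; 2 allyltributylstannane
Product: 3 (3R,1E)-1-(3,4-dimethoxyphenyl)hexa-1,5-dien-3-ol
Conditions: (R)-BINOL (20 mol%), Ti(OiPr)4 (10 mol%), 4 Å molecular sieves, CH2Cl2, −20 °C; aq. NaHCO3
Reagents that add atoms: allyltributylstannane (2), C=CC[Sn](CCCC)(CCCC)CCCC
Why: Keck asymmetric allylation; the (R)-BINOL–titanium Lewis acid exposes the Re face of the enal carbonyl to the allylstannane, which should set the carbinol centre as R, and 1,2-addition is the normal mode for allylstannanes with enals.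

Step 2
Reactants: 3 (3R,1E)-1-(3,4-dimethoxyphenyl)hexa-1,5-dien-3-ol; 4 acryloyl chloride
Product: 5 (3R,1E)-1-(3,4-dimethoxyphenyl)hexa-1,5-dien-3-yl prop-2-enoate
Conditions: acryloyl chloride, Et3N, DMAP (cat.), CH2Cl2, 0 °C
Reagents that add atoms: acryloyl chloride (4), C=CC(=O)Cl
Why: O-acylation of the secondary allylic alcohol with an acid chloride and amine base; the carbinol centre is not involved and keeps its configuration.

Step 3
Reactants: 5 (3R,1E)-1-(3,4-dimethoxyphenyl)hexa-1,5-dien-3-yl prop-2-enoate
Product: 6 (6R)-6-[(E)-2-(3,4-dimethoxyphenyl)ethenyl]-5,6-dihydro-2H-pyran-2-one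
Conditions: second-generation Grubbs catalyst RuCl2(=CHPh)(PCy3)(H2IMes) (3 mol%), CH2Cl2 (0.01 M), 40 °C
Reagents that add atoms: none
Why: Ring-closing metathesis; the catalyst loads on the terminal allyl alkene and closes onto the acrylate to the six-membered unsaturated lactone with loss of ethylene, while the less reactive internal styryl alkene could only close a cyclobutene from that alkylidene and stays E.

Step 4
Reactants: 7 2-methoxy-4-(4,4,5,5-tetramethyl-1,3,2-dioxaborolan-2-yl)phenol; 8 chloromethyl methyl ether
Product: 9 2-[3-methoxy-4-(methoxymethoxy)phenyl]-4,4,5,5-tetramethyl-1,3,2-dioxaborolane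
Conditions: MOMCl, iPr2NEt, CH2Cl2, 0 °C → rt
Reagents that add atoms: chloromethyl methyl ether (8), COCCl
Why: O-alkylation of the phenol; the pinacol boronate is inert here, and the methoxymethyl ether tolerates every basic and organometallic step that follows and leaves in the final acidic work-up.

Step 5
Reactants: 6 (6R)-6-[(E)-2-(3,4-dimethoxyphenyl)ethenyl]-5,6-dihydro-2H-pyran-2-one; 9 2-[3-methoxy-4-(methoxymethoxy)phenyl]-4,4,5,5-tetramethyl-1,3,2-dioxaborolane
Product: 10 (4S,6R)-6-[(E)-2-(3,4-dimethoxyphenyl)ethenyl]-4-[3-methoxy-4-(methoxymethoxy)phenyl]oxan-2-one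
Conditions: [Rh(OH)(cod)]2 (3 mol%), 9 (2 equiv), 1,4-dioxane/H2O 10:1, 40 °C
Reagents that add atoms: 2-[3-methoxy-4-(methoxymethoxy)phenyl]-4,4,5,5-tetramethyl-1,3,2-dioxaborolane (9), COCOc1ccc(B2OC(C)(C)C(C)(C)O2)cc1OC
Why: Hayashi–Miyaura reaction (rhodium-catalysed conjugate arylation of an enoate); the aryl–rhodium species formed from 9 inserts the lactone C=C at C4 and water protonates the rhodium enolate. Attack anti to the pseudo-equatorial C6 styryl group, the usual course of organometallic additions to 6-substituted 5,6-dihydropyran-2-ones, should set the new centre as 4S (4,6-trans).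

Step 6
Reactants: 10 (4S,6R)-6-[(E)-2-(3,4-dimethoxyphenyl)ethenyl]-4-[3-methoxy-4-(methoxymethoxy)phenyl]oxan-2-one
Product: 13 (1S,2S,6R)-6-(3,4-dimethoxyphenyl)-2-[3-methoxy-4-(methoxymethoxy)phenyl]cyclohex-4-ene-1-carboxylic acid (all-cis), via silyl ketene acetal 11 (not isolated), via silyl ester 12 (not isolated)
Conditions: LiN(iPr)2 (1.15 equiv), THF, −78 °C; TBSCl (1.3 equiv), DMPU, −78 °C → rt; solvent switch to toluene, 90 °C; then AcOH/THF/H2O, rt
Reagents that add atoms: none
Why: This is an Ireland–Claisen rearrangement run as a ring contraction of a 6-alkenyl δ-lactone, a known way to turn such lactones into cyclohex-3-enecarboxylic acids. LiN(iPr)2 removes a proton from the only enolisable carbon (C1) and O-silylation gives the cyclic ketene acetal 11, whose C1=C(OSi)–O–C4–C5=C6 array undergoes a concerted suprafacial [3,3] shift on heating: C1–C6 forms, C4–O breaks and the styrene bond C5=C6 moves to C4=C5. The cyclohexene closes through the new C1–C6 σ bond inside a six-membered pericyclic array that the C2–C3 bridge forces into a boat (bicyclo[2.2.2]octane-like) shape, while the lactone ring opens. C6 is set by 1,3-chirality transfer from the carbinol carbon: the bond forms on the face of the E-alkene from which oxygen leaves, which places the aryl group on the ring face that the oxygen occupied. C1 is set by the fixed geometry of the endocyclic ketene acetal in the boat: the carboxyl carbon stays on the face of the departing oxygen, hence cis to the C6 aryl group. C2 is not touched, and because it is trans to the styryl group in 10 its aryl group lies on the same face, so 13 is the all-cis isomer with C2 and C6 already in the configuration of the target. The step needs the concerted path to beat ionisation of the allylic C–O bond and needs a single enolate; the nonpolar solvent, the neutral silyl ketene acetal and the single α-CH2 group secure this, and the configuration at C1 is corrected in step 8.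

Step 7
Reactants: 13 (1S,2S,6R)-6-(3,4-dimethoxyphenyl)-2-[3-methoxy-4-(methoxymethoxy)phenyl]cyclohex-4-ene-1-carboxylic acid; 14 methyllithium
Product: 15 1-[(1S,2S,6R)-6-(3,4-dimethoxyphenyl)-2-[3-methoxy-4-(methoxymethoxy)phenyl]cyclohex-4-en-1-yl]ethan-1-one (all-cis)
Conditions: MeLi (3.5 equiv), THF, 0 °C → rt; inverse quench into ice-cold 0.5 M HCl
Reagents that add atoms: methyllithium (14), [Li]C
Why: Addition of methyllithium to the lithium carboxylate gives a gem-dialkoxide that collapses to the ketone only on the inverse acidic quench, so over-addition is avoided; no stereocentre is at risk because no enolisable ketone exists before work-up.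

Step 8
Reactants: 15 1-[(1S,2S,6R)-6-(3,4-dimethoxyphenyl)-2-[3-methoxy-4-(methoxymethoxy)phenyl]cyclohex-4-en-1-yl]ethan-1-one
Product: 16 1-[(1R,2S,6R)-6-(3,4-dimethoxyphenyl)-2-[3-methoxy-4-(methoxymethoxy)phenyl]cyclohex-4-en-1-yl]ethan-1-one (acetyl trans to both aryl groups)
Conditions: NaOMe (0.3 equiv), MeOH/THF, 50 °C; AcOH quench
Reagents that add atoms: none
Why: Base-mediated epimerisation through the C1 enolate (thermodynamic control); 15 can only hold its acetyl group axial between two equatorial aryl groups whereas 16 has all three substituents equatorial, so the equilibrium should favour 16, and any residual 15 would be separated and resubmitted. C2 and C6 are not acidic and the γ,δ-alkene cannot move into conjugation through this enolate.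

Step 9
Reactants: 16 1-[(1R,2S,6R)-6-(3,4-dimethoxyphenyl)-2-[3-methoxy-4-(methoxymethoxy)phenyl]cyclohex-4-en-1-yl]ethan-1-one; 17 ethyl acetate
Product: 18 1-[(1R,2S,6R)-6-(3,4-dimethoxyphenyl)-2-[3-methoxy-4-(methoxymethoxy)phenyl]cyclohex-4-en-1-yl]butane-1,3-dione
Conditions: NaH (3 equiv), EtOAc (6 equiv), THF, 0 → 50 °C; cold 1 M HCl
Reagents that add atoms: ethyl acetate (17), CCOC(C)=O
Why: Crossed Claisen condensation; under equilibrating conditions only acylation at the methyl group gives a diketone that is drained as its stabilised sodium enolate, so the chain grows at CH3, and C1 already has its thermodynamic configuration.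

Step 10
Reactants: 18 1-[(1R,2S,6R)-6-(3,4-dimethoxyphenyl)-2-[3-methoxy-4-(methoxymethoxy)phenyl]cyclohex-4-en-1-yl]butane-1,3-dione; 19 vanillin
Product: 22 target CNP0290899.1 (1Z,4E)-1-[(1R,2S,6R)-6-(3,4-dimethoxyphenyl)-2-(4-hydroxy-3-methoxyphenyl)cyclohex-4-en-1-yl]-3-hydroxy-5-(4-hydroxy-3-methoxyphenyl)penta-2,4-dien-1-one, via boron chelate 20 (not isolated), via boron chelate 21 (not isolated)
Conditions: B2O3 (0.7 equiv), B(OBu)3 (2 equiv), EtOAc, 70 °C; then 19 (1.05 equiv), n-BuNH2 (0.3 equiv, added slowly), 70 °C; then 1 M aq. HCl/MeOH, 55 °C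
Reagents that add atoms: vanillin (19), COc1cc(C=O)ccc1O
Why: Pabon reaction (boron-templated aldol condensation of a 1,3-diketone); chelation to boron blocks the central CH2 and makes the terminal CH3 the nucleophile, which condenses with the free-phenol aldehyde to the E-styryl unit, while the hindered C1 methine does not compete. Warm methanolic HCl then hydrolyses the boron chelate and cleaves the aryl methoxymethyl ether; C1 keeps its thermodynamic configuration.

## Compound list

1 | (E)-3-(3,4-dimethoxyphenyl)prop-2-enal | COc1ccc(/C=C/C=O)cc1OC | starting material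
2 | allyltributylstannane | C=CC[Sn](CCCC)(CCCC)CCCC | starting material
3 | (3R,1E)-1-(3,4-dimethoxyphenyl)hexa-1,5-dien-3-ol | C=CC[C@@H](O)/C=C/c1ccc(OC)c(OC)c1 | intermediate
4 | acryloyl chloride | C=CC(=O)Cl | starting material
5 | (3R,1E)-1-(3,4-dimethoxyphenyl)hexa-1,5-dien-3-yl prop-2-enoate | C=CC[C@@H](OC(=O)C=C)/C=C/c1ccc(OC)c(OC)c1 | intermediate
6 | (6R)-6-[(E)-2-(3,4-dimethoxyphenyl)ethenyl]-5,6-dihydro-2H-pyran-2-one | O=C1C=CC[C@H](/C=C/c2ccc(OC)c(OC)c2)O1 | intermediate
7 | 2-methoxy-4-(4,4,5,5-tetramethyl-1,3,2-dioxaborolan-2-yl)phenol | COc1cc(B2OC(C)(C)C(C)(C)O2)ccc1O | starting material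
8 | chloromethyl methyl ether | COCCl | starting material
9 | 2-[3-methoxy-4-(methoxymethoxy)phenyl]-4,4,5,5-tetramethyl-1,3,2-dioxaborolane | COCOc1ccc(B2OC(C)(C)C(C)(C)O2)cc1OC | intermediate
10 | (4S,6R)-6-[(E)-2-(3,4-dimethoxyphenyl)ethenyl]-4-[3-methoxy-4-(methoxymethoxy)phenyl]oxan-2-one (4,6-trans) | O=C1C[C@@H](c2ccc(OCOC)c(OC)c2)C[C@H](/C=C/c2ccc(OC)c(OC)c2)O1 | intermediate
11 | tert-butyl{[(2R,4S)-2-[(E)-2-(3,4-dimethoxyphenyl)ethenyl]-4-[3-methoxy-4-(methoxymethoxy)phenyl]-3,4-dihydro-2H-pyran-6-yl]oxy}dimethylsilane (silyl ketene acetal of 10) | CC(C)(C)[Si](C)(C)OC1=C[C@@H](c2ccc(OCOC)c(OC)c2)C[C@H](/C=C/c2ccc(OC)c(OC)c2)O1 | intermediate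
12 | tert-butyldimethylsilyl (1S,2S,6R)-6-(3,4-dimethoxyphenyl)-2-[3-methoxy-4-(methoxymethoxy)phenyl]cyclohex-4-ene-1-carboxylate (all-cis) | CC(C)(C)[Si](C)(C)OC(=O)[C@H]1[C@@H](c2ccc(OCOC)c(OC)c2)CC=C[C@H]1c1ccc(OC)c(OC)c1 | intermediate
13 | (1S,2S,6R)-6-(3,4-dimethoxyphenyl)-2-[3-methoxy-4-(methoxymethoxy)phenyl]cyclohex-4-ene-1-carboxylic acid (all-cis) | OC(=O)[C@H]1[C@@H](c2ccc(OCOC)c(OC)c2)CC=C[C@H]1c1ccc(OC)c(OC)c1 | intermediate
14 | methyllithium | [Li]C | starting material
15 | 1-[(1S,2S,6R)-6-(3,4-dimethoxyphenyl)-2-[3-methoxy-4-(methoxymethoxy)phenyl]cyclohex-4-en-1-yl]ethan-1-one (all-cis) | CC(=O)[C@H]1[C@@H](c2ccc(OCOC)c(OC)c2)CC=C[C@H]1c1ccc(OC)c(OC)c1 | intermediate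
16 | 1-[(1R,2S,6R)-6-(3,4-dimethoxyphenyl)-2-[3-methoxy-4-(methoxymethoxy)phenyl]cyclohex-4-en-1-yl]ethan-1-one (acetyl trans to both aryl groups) | CC(=O)[C@@H]1[C@@H](c2ccc(OCOC)c(OC)c2)CC=C[C@H]1c1ccc(OC)c(OC)c1 | intermediate
17 | ethyl acetate | CCOC(C)=O | starting material
18 | 1-[(1R,2S,6R)-6-(3,4-dimethoxyphenyl)-2-[3-methoxy-4-(methoxymethoxy)phenyl]cyclohex-4-en-1-yl]butane-1,3-dione (drawn as diketo tautomer) | CC(=O)CC(=O)[C@@H]1[C@@H](c2ccc(OCOC)c(OC)c2)CC=C[C@H]1c1ccc(OC)c(OC)c1 | intermediate
19 | vanillin (4-hydroxy-3-methoxybenzaldehyde) | COc1cc(C=O)ccc1O | starting material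
20 | dibutoxyboron chelate of diketone 18 (drawn as the 2,2-dibutoxy-1,3,2-dioxaborinine form) | CCCCO[B-]1(OCCCC)OC(C)=CC([C@@H]2[C@@H](c3ccc(OCOC)c(OC)c3)CC=C[C@H]2c2ccc(OC)c(OC)c2)=[O+]1 | intermediate
21 | dibutoxyboron chelate of the condensation product (methoxymethyl ether of the target, E-styryl arm in place) | CCCCO[B-]1(OCCCC)OC(/C=C/c2ccc(O)c(OC)c2)=CC([C@@H]2[C@@H](c3ccc(OCOC)c(OC)c3)CC=C[C@H]2c2ccc(OC)c(OC)c2)=[O+]1 | intermediate
22 | (1Z,4E)-1-[(1R,2S,6R)-6-(3,4-dimethoxyphenyl)-2-(4-hydroxy-3-methoxyphenyl)cyclohex-4-en-1-yl]-3-hydroxy-5-(4-hydroxy-3-methoxyphenyl)penta-2,4-dien-1-one (CNP0290899.1) | COc1cc(/C=C/C(O)=C/C(=O)[C@@H]2[C@@H](c3ccc(O)c(OC)c3)CC=C[C@H]2c2ccc(OC)c(OC)c2)ccc1O | target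

## Step count and risk

Total step count: 10. Longest linear sequence: 9 steps (1 → 3 → 5 → 6 → 10 → 13 → 15 → 16 → 18 → 22; step 4 is a one-step side branch).

**Step 6 (key step).** The most likely failure is heterolysis of the allylic C–O bond of 11, which would give a para-alkoxy-stabilised cinnamyl-type cation, competing with the concerted shift in the enforced boat. That would erode chirality transfer to C6 or end in elimination to an open-chain dienoic acid. Incomplete O-silylation would return lactone. The fallback moves the acetyl group in before the rearrangement and uses an anion-accelerated, decarboxylative variant that needs neither the silyl ketene acetal nor acid 13. It sets out from 10. C-acetylation of the lactone enolate (LiN(SiMe3)2, 2.1 equiv, THF, −78 °C, then 1-acetylimidazole) would give the 3-acetyl lactone F1, an allylic β-keto ester. Its dianion (LiN(iPr)2, 2.2 equiv, THF, −78 °C → reflux) should undergo a Carroll rearrangement through the same boat array to the ring-contracted β-keto acid F2, with C6 set in the same sense. Acidification and gentle warming would expel CO2 and give the methyl ketone as a C1 epimer mixture. The conditions of step 8 equilibrate this mixture, and the route is rejoined at 16.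

**Step 5.** Facial selectivity rests on the substrate alone and may be poor. The aryl–rhodium species could also insert into the styrene and open the allylic lactone by β-oxygen elimination, and the electron-rich boronate may protodeboronate. The fallback puts the aryl group on an acyclic enoate under catalyst control and closes the lactone afterwards. It sets out from 3. Cross-metathesis with methyl acrylate (second-generation Hoveyda–Grubbs catalyst RuCl2(=CH-o-OiPrC6H4)(H2IMes), CH2Cl2, 40 °C) would give the hydroxy dienoate F3. Conjugate arylation with 9 under Rh(acac)(C2H4)2 and the BINAP enantiomer matched to the 3S product (expected to be (R)-BINAP by the usual model) would give the hydroxy ester F4. Lactonisation (DBU cat., toluene, 80 °C) would then rejoin the route at 10.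

**Step 7.** The carboxylate of 13 is axial and flanked by two aryl-bearing carbons, so addition may be slow, leaving recovered acid, or ketone released during the quench may be over-methylated. The fallback sets out from 13. Activation with carbonyldiimidazole and coupling with N,O-dimethylhydroxylamine hydrochloride would give the Weinreb amide F5. MeMgBr (THF, 0 °C) stops cleanly at the ketone and rejoins the route at 15.

**Step 10.** Condensation may be incomplete or occur twice on the aldehyde-derived side, and the longer acid treatment needed to remove the methoxymethyl group may degrade the curcuminoid. The fallback replaces the boron template by a diketone dianion aldol. It sets out from 18 and from 19. Vanillin is first converted to 3-methoxy-4-(methoxymethoxy)benzaldehyde F6 (MOMCl, iPr2NEt). The dianion of 18 (LiN(iPr)2, 2.2 equiv, THF, −78 °C), which reacts at the terminal carbon, would add to F6 to give the aldol F7. Methanolic HCl at 50 °C should dehydrate F7 to the E-enone and remove both methoxymethyl groups, rejoining the route at 22.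

## Further compounds

F1 | step 6 | 3-acetyl derivative of lactone 10, (4S,6R), C3 epimers and enol | O=C1C(C(C)=O)[C@@H](c2ccc(OCOC)c(OC)c2)C[C@H](/C=C/c2ccc(OC)c(OC)c2)O1
F2 | step 6 | 1-acetyl-6-(3,4-dimethoxyphenyl)-2-[3-methoxy-4-(methoxymethoxy)phenyl]cyclohex-4-ene-1-carboxylic acid, carboxyl cis to both aryl groups | CC(=O)[C@]1(C(=O)O)[C@@H](c2ccc(OCOC)c(OC)c2)CC=C[C@H]1c1ccc(OC)c(OC)c1
F3 | step 5 | methyl (2E,5R,6E)-7-(3,4-dimethoxyphenyl)-5-hydroxyhepta-2,6-dienoate | COC(=O)/C=C/C[C@@H](O)/C=C/c1ccc(OC)c(OC)c1
F4 | step 5 | methyl (3S,5R,6E)-7-(3,4-dimethoxyphenyl)-5-hydroxy-3-[3-methoxy-4-(methoxymethoxy)phenyl]hept-6-enoate | COC(=O)C[C@@H](c1ccc(OCOC)c(OC)c1)C[C@@H](O)/C=C/c1ccc(OC)c(OC)c1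
F5 | step 7 | (1S,2S,6R)-6-(3,4-dimethoxyphenyl)-N-methoxy-2-[3-methoxy-4-(methoxymethoxy)phenyl]-N-methylcyclohex-4-ene-1-carboxamide (all-cis) | CON(C)C(=O)[C@H]1[C@@H](c2ccc(OCOC)c(OC)c2)CC=C[C@H]1c1ccc(OC)c(OC)c1
F6 | step 10 | 3-methoxy-4-(methoxymethoxy)benzaldehyde | COCOc1ccc(C=O)cc1OC
F7 | step 10 | 5-hydroxy-5-[3-methoxy-4-(methoxymethoxy)phenyl]-1-[(1R,2S,6R)-6-(3,4-dimethoxyphenyl)-2-[3-methoxy-4-(methoxymethoxy)phenyl]cyclohex-4-en-1-yl]pentane-1,3-dione, carbinol epimers | COCOc1ccc(C(O)CC(=O)CC(=O)[C@@H]2[C@@H](c3ccc(OCOC)c(OC)c3)CC=C[C@H]2c2ccc(OC)c(OC)c2)cc1OC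
A1 | alternative 1 | (E)-1-(3,4-dimethoxyphenyl)buta-1,3-diene | C=C/C=C/c1ccc(OC)c(OC)c1
A2 | alternative 1 | curcumin | COc1cc(/C=C/C(O)=C/C(=O)/C=C/c2ccc(O)c(OC)c2)ccc1O
A3 | alternative 1 | endo Diels–Alder adduct, acyl cis to the C6 aryl group and the two aryl groups trans, one enantiomer of the racemate drawn | COc1cc(/C=C/C(O)=C/C(=O)[C@@H]2[C@@H](c3ccc(O)c(OC)c3)CC=C[C@@H]2c2ccc(OC)c(OC)c2)ccc1O
A4 | alternative 2 | 2-[1-(3,4-dimethoxyphenyl)prop-2-enyl]-3-[3-methoxy-4-(methoxymethoxy)phenyl]hex-5-enoic acid with the configuration of the target at all three centres | OC(=O)[C@@H]([C@H](c1ccc(OC)c(OC)c1)C=C)[C@@H](c1ccc(OCOC)c(OC)c1)CC=C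
A5 | alternative 2 | (E)-3-(3,4-dimethoxyphenyl)prop-2-enyl (3S)-3-[3-methoxy-4-(methoxymethoxy)phenyl]hex-5-enoate | C=CC[C@H](c1ccc(OCOC)c(OC)c1)CC(=O)OC/C=C/c1ccc(OC)c(OC)c1
A6 | alternative 3 | (1S)-N-(quinolin-8-yl)cyclohex-3-ene-1-carboxamide | O=C(Nc1cccc2cccnc12)[C@H]1CCC=CC1
A7 | alternative 3 | all-cis 6-(3,4-dimethoxyphenyl)-2-[3-methoxy-4-(methoxymethoxy)phenyl]-N-(quinolin-8-yl)cyclohex-4-ene-1-carboxamide | O=C(Nc1cccc2cccnc12)[C@H]1[C@@H](c2ccc(OCOC)c(OC)c2)CC=C[C@H]1c1ccc(OC)c(OC)c1
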